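A direct plan would join C7 to C8: the aryl vinyl ether A1 would take up 3,4,5-trimethoxybenzaldehyde A2 in a carbene-catalysed enantioselective hydroacylation to give the (S)-α-aryloxy ketone A3, which a bulky hydride would reduce under Felkin–Anh control to the threo alcohol. Its weakest steps would be the intermolecular hydroacylation of the vinyl ether (an acyl-anion equivalent would have to add to an unactivated, electron-rich alkene in preference to a second aldehyde, and would set C8 alone) and the hydride reduction of the ketone (C7 would be set in a separate, substrate-controlled event next to an enolisable C8, so that erythro isomer and loss of enantiopurity would be expected).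

The route rests on disconnecting C7–OH and C8–H, not a carbon–carbon bond: both stereocentres are traced back to the flat (E)-enol ether 6, in which the C8–O–C4′ ether to ring B is already in place at an sp2 carbon. One reagent-controlled syn hydroboration–oxidation would put boron on C7, benzylic to ring A and β to the ether oxygen, and hydrogen on C8 from the same face; the threo relationship then follows from the alkene geometry and the absolute configuration from the pinene-derived borane. No acyl-anion addition to a vinyl ether and no reduction of an epimerisable α-aryloxy ketone remain; 6 itself comes from a stereodefined alkenylboronate and methyl vanillate.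

Key step: step 4

Numbering used: C7 is the benzylic carbinol carbon, C8 the aryloxy-bearing carbon, C9 the methyl group; ring A is the 3,4,5-trimethoxyphenyl ring and ring B the benzoate ring, whose C4′ carries the ether oxygen.
Assumption: the facial preference of IpcBH2 from (+)-α-pinene, known for trisubstituted hydrocarbon alkenes, is taken to hold for enol ether 6; if the opposite sense were found, the reagent from (−)-α-pinene would be used.

Step 1
Reactants: 1 5-iodo-1,2,3-trimethoxybenzene; 2 propyne
Product: 3 1,2,3-trimethoxy-5-(prop-1-yn-1-yl)benzene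
Conditions: PdCl2(PPh3)2 (2 mol%), CuI (4 mol%), Et3N, THF, 2 (excess, balloon), rt
Reagents that add atoms: none
Why: Sonogashira coupling (oxidative addition of the aryl iodide to zerovalent palladium, transmetalation from the copper acetylide, reductive elimination); no stereocentre is involved and the methoxy groups are inert.

Step 2
Reactants: 3 1,2,3-trimethoxy-5-(prop-1-yn-1-yl)benzene
Product: 4 4,4,5,5-tetramethyl-2-[(Z)-1-(3,4,5-trimethoxyphenyl)prop-1-en-2-yl]-1,3,2-dioxaborolane
Conditions: CuCl (5 mol%), NaOtBu (10 mol%), P(p-tol)3 (6 mol%), B2pin2 (1.1 equiv), MeOH (2 equiv), THF, rt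
Reagents that add atoms: bis(pinacolato)diboron, CC1(C)OB(OC1(C)C)B1OC(C)(C)C(C)(C)O1
Why: Copper-catalysed formal hydroboration of an internal aryl alkyne (syn borylcupration, then protonation of the alkenylcopper by methanol with retention): boron should go to the methyl-bearing carbon because copper prefers the aryl-bearing carbon, and the syn addition places ring A and the methyl group cis (Z), the geometry that later becomes threo.

Step 3
Reactants: 4 4,4,5,5-tetramethyl-2-[(Z)-1-(3,4,5-trimethoxyphenyl)prop-1-en-2-yl]-1,3,2-dioxaborolane; 5 methyl vanillate (methyl 4-hydroxy-3-methoxybenzoate)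
Product: 6 methyl 3-methoxy-4-{[(E)-1-(3,4,5-trimethoxyphenyl)prop-1-en-2-yl]oxy}benzoate
Conditions: Cu(OAc)2 (0.5 equiv), Et3N (3 equiv), 4 Å MS, O2 (balloon), CH2Cl2, rt; 4 (1.5 equiv)
Reagents that add atoms: none
Why: Chan–Lam–Evans oxidative C–O coupling of a phenol with an alkenylboronate (transmetalation to the divalent copper phenoxide, oxidation to trivalent copper, reductive elimination, with O2 as terminal oxidant); the alkene geometry should be retained, so ring A and the aryloxy group end up trans (E), and no stereocentre is formed.

Step 4
Reactants: 6 methyl 3-methoxy-4-{[(E)-1-(3,4,5-trimethoxyphenyl)prop-1-en-2-yl]oxy}benzoate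
Product: 8 methyl 4-{[(1S,2S)-1-hydroxy-1-(3,4,5-trimethoxyphenyl)propan-2-yl]oxy}-3-methoxybenzoate, via benzylic isopinocampheylborane 7 (not isolated)
Conditions: IpcBH2 from (+)-α-pinene (1.3 equiv, BF3-free solution), THF, −25 °C; then MeOH, NaBO3·4H2O, THF/H2O, 0 °C to rt
Reagents that add atoms: sodium perborate, [Na+].[Na+].O[B-]1(O)OO[B-](O)(O)OO1
Why: Proposed new method: the B–H bond of the chiral monoalkylborane would add across C7=C8 of 6 in a concerted four-centre syn addition, boron going to C7 because that carbon is the nucleophilic β-carbon of the enol ether, benzylic to ring A and the less substituted terminus, and hydrogen to C8, to give borane 7, whose C7–B bond is then oxidised with retention by 1,2-shift of C7 from boron to peroxide oxygen. The closest known reactions are the asymmetric hydroboration–oxidation of trisubstituted alkenes such as 1-arylcycloalkenes with this borane and the achiral hydroboration–oxidation of enol ethers to β-alkoxy alcohols; an acyclic trisubstituted aryl enol ether has not been shown with the chiral reagent. No ring is closed. C7 and C8 are created in the same event: the threo relationship follows from syn addition to the E alkene, in which ring A and the C9 methyl group are cis, and the absolute configuration (7S,8S) from the isopinocampheyl group, which by the precedent of trisubstituted alkenes shields one face of the carbon that receives boron. The step needs regioselectivity, secured by the three concordant biases named above, and survival of the β-aryloxyborane against loss of the aryloxide, for which the low temperature, the absence of Lewis acid and the mild perborate oxidation, which also spares the methyl ester, are chosen.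

## Compound list

1 | 5-iodo-1,2,3-trimethoxybenzene | COc1cc(I)cc(OC)c1OC | starting material
2 | propyne | CC#C | starting material
3 | 1,2,3-trimethoxy-5-(prop-1-yn-1-yl)benzene | CC#Cc1cc(OC)c(OC)c(OC)c1 | intermediate
4 | 4,4,5,5-tetramethyl-2-[(Z)-1-(3,4,5-trimethoxyphenyl)prop-1-en-2-yl]-1,3,2-dioxaborolane | C/C(B1OC(C)(C)C(C)(C)O1)=C\c1cc(OC)c(OC)c(OC)c1 | intermediate
5 | methyl vanillate (methyl 4-hydroxy-3-methoxybenzoate) | COC(=O)c1ccc(O)c(OC)c1 | starting material
6 | methyl 3-methoxy-4-{[(E)-1-(3,4,5-trimethoxyphenyl)prop-1-en-2-yl]oxy}benzoate | COC(=O)c1ccc(O/C(C)=C/c2cc(OC)c(OC)c(OC)c2)c(OC)c1 | intermediate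
7 | [(1S,2S)-2-(2-methoxy-4-methoxycarbonylphenoxy)-1-(3,4,5-trimethoxyphenyl)propyl](isopinocampheyl)borane, written as the monomer | COC(=O)c1ccc(O[C@@H](C)[C@@H]([BH][C@@H]2C[C@@H]3C[C@H]([C@H]2C)C3(C)C)c2cc(OC)c(OC)c(OC)c2)c(OC)c1 | intermediate
8 | methyl 4-{[(1S,2S)-1-hydroxy-1-(3,4,5-trimethoxyphenyl)propan-2-yl]oxy}-3-methoxybenzoate | COC(=O)c1ccc(O[C@@H](C)[C@@H](O)c2cc(OC)c(OC)c(OC)c2)c(OC)c1 | target

Total step count: 4. Longest linear sequence: 4 steps (1 → 3 → 4 → 6 → 8).

Steps most likely to fail

Step 4: facial discrimination by the chiral borane may be poor on an enol ether; the threo relationship is not at risk, because it follows from the syn addition. A fallback by known chemistry would set out from 6: hydroboration with BH3·SMe2 (THF, 0 °C) and the same perborate oxidation would give the racemic threo alcohol F1. Esterification with (S)-O-methylmandelic acid (DCC, DMAP, CH2Cl2) would give two diastereomeric esters, the (7S,8S)-ester F2 and the (7R,8R)-ester F3, to be separated on silica gel. Methanolysis of F2 (K2CO3, MeOH, rt), which is degenerate at the methyl benzoate, would come back to the route at 8.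

Step 3: transmetalation of the α-methyl-substituted alkenylboronate to copper may be slow, so that protodeboronation and oxidative homocoupling would consume 4. A fallback would set out from 4: iododeboronation (NaOH, then I2, THF/H2O, 0 °C, retention of geometry) would give (E)-5-(2-iodoprop-1-en-1-yl)-1,2,3-trimethoxybenzene F4. An Ullmann-type vinylation of 5 with F4 (CuI, N,N-dimethylglycine, Cs2CO3, dioxane, 90 °C; monovalent copper catalysis, retention of geometry) would come back to the route at 6.

Step 2: regiocontrol of the borylcupration may be incomplete, part of the boron being delivered to the aryl-bearing carbon. A fallback would set out from 3: hydrozirconation with Cp2Zr(H)Cl (THF, 40 °C, slight excess so that zirconium equilibrates to the less hindered, methyl-bearing carbon) would give the alkenylzirconocene chloride F5. This would be brominated in the flask with NBS (retention) to (E)-5-(2-bromoprop-1-en-1-yl)-1,2,3-trimethoxybenzene F6. Copper-catalysed coupling of F6 with 5 (CuI, 3,4,7,8-tetramethyl-1,10-phenanthroline, Cs2CO3, toluene, 110 °C) would come back to the route at 6, bypassing 4.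

Further compounds

F1 | step 4 | racemic threo alcohol, methyl 4-{[(1S*,2S*)-1-hydroxy-1-(3,4,5-trimethoxyphenyl)propan-2-yl]oxy}-3-methoxybenzoate (both enantiomers) | COC(=O)c1ccc(O[C@@H](C)[C@@H](O)c2cc(OC)c(OC)c(OC)c2)c(OC)c1.COC(=O)c1ccc(O[C@H](C)[C@H](O)c2cc(OC)c(OC)c(OC)c2)c(OC)c1
F2 | step 4 | methyl 3-methoxy-4-{[(1S,2S)-1-{[(2S)-2-methoxy-2-phenylacetyl]oxy}-1-(3,4,5-trimethoxyphenyl)propan-2-yl]oxy}benzoate | COC(=O)c1ccc(O[C@@H](C)[C@@H](OC(=O)[C@@H](OC)c2ccccc2)c2cc(OC)c(OC)c(OC)c2)c(OC)c1
F3 | step 4 | methyl 3-methoxy-4-{[(1R,2R)-1-{[(2S)-2-methoxy-2-phenylacetyl]oxy}-1-(3,4,5-trimethoxyphenyl)propan-2-yl]oxy}benzoate | COC(=O)c1ccc(O[C@H](C)[C@H](OC(=O)[C@@H](OC)c2ccccc2)c2cc(OC)c(OC)c(OC)c2)c(OC)c1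
F4 | step 3 | (E)-5-(2-iodoprop-1-en-1-yl)-1,2,3-trimethoxybenzene | C/C(I)=C\c1cc(OC)c(OC)c(OC)c1
F5 | step 2 | chlorobis(cyclopentadienyl)[(E)-1-(3,4,5-trimethoxyphenyl)prop-1-en-2-yl]zirconium | C/C(=C\c1cc(OC)c(OC)c(OC)c1)[Zr](Cl)(C1C=CC=C1)C1C=CC=C1
F6 | step 2 | (E)-5-(2-bromoprop-1-en-1-yl)-1,2,3-trimethoxybenzene | C/C(Br)=C\c1cc(OC)c(OC)c(OC)c1
A1 | direct plan | methyl 3-methoxy-4-(vinyloxy)benzoate | COC(=O)c1ccc(OC=C)c(OC)c1
A2 | direct plan | 3,4,5-trimethoxybenzaldehyde | COc1cc(C=O)cc(OC)c1OC
A3 | direct plan | methyl 3-methoxy-4-{[(2S)-1-oxo-1-(3,4,5-trimethoxyphenyl)propan-2-yl]oxy}benzoate | COC(=O)c1ccc(O[C@@H](C)C(=O)c2cc(OC)c(OC)c(OC)c2)c(OC)c1
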